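## Retrosynthetic overview
1. Renealtin A ⇒ removal of one MOM ether and one aryl acetate from a protected all-cis oxolane.
2. C2–C3 bond: an oxolanyl oxocarbenium ion (from a γ-lactol) plus the enol silane of acetovanillone. C3 is set last, cis to the C5 oxygen.
3. The γ-lactol is the only ring and closes by itself. It comes from oxidation at the terminal carbon of a syn 1-aryl-3-(MOM-oxy)pent-4-en-2-ol.
4. Key C5–C6 bond: the two oxygen-bearing carbons of the vicinal pair are joined directly. C5 acts as a 1-oxyallyl anion (α-alkoxy carbanion, d1 synthon, from allyl MOM ether on chiral boron). C6 is the carbonyl carbon of an arylacetaldehyde. C5 and C6 are set together.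
5. The arylacetaldehyde ⇒ ozonolysis of eugenyl acetate.

Assumption: positions follow diarylheptanoid numbering (C1 ketone carbon to C7 benzylic CH2), in which the given SMILES is (3R,5R,6R), that is (2R,3R,5R) and all-cis on the oxolane.

## Route

Step 1
Reactants: 1 eugenyl acetate (4-allyl-2-methoxyphenyl acetate)
Product: 3 2-methoxy-4-(2-oxoethyl)phenyl acetate, via ozonide 2 (not isolated)
Conditions: O3 (1 equiv), CH2Cl2, −78 °C; Me2S, −78 °C to rt
Reagents that add atoms: ozone, [O-][O+]=O
Why: Criegee ozonolysis with reductive work-up: the terminal alkene is far more ozonophilic than the acetate-damped arene, so one equivalent of O3 cleaves only the allyl group, and no stereocentre is involved.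

Step 2
Reactants: 4 allyl alcohol
Product: 5 allyl methoxymethyl ether (3-(methoxymethoxy)prop-1-ene)
Conditions: CH2(OMe)2 (large excess), LiBr (20 mol %), TsOH·H2O (10 mol %), rt; distil from CaH2
Reagents that add atoms: dimethoxymethane, COCOC
Why: Acid-catalysed transacetalisation: the primary alcohol exchanges with one methoxy group of the excess dimethoxymethane, which drives the equilibrium and avoids chloromethyl methyl ether.

Step 3 (key step)
Reactants: 3 2-methoxy-4-(2-oxoethyl)phenyl acetate; 5 allyl methoxymethyl ether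
Product: 9 4-[(2R,3R)-2-hydroxy-3-(methoxymethoxy)pent-4-en-1-yl]-2-methoxyphenyl acetate, via oxyallyllithium 6 (not isolated), via allylborane 7 (not isolated), via borinate 8 (not isolated)
Conditions: 5, s-BuLi, THF, −78 °C; (−)-Ipc2BOMe, −78 °C; BF3·OEt2, then 3, −78 °C, 3 h; pH 7 buffer, 30% H2O2, MeOH, 0 °C to rt
Reagents that add atoms: none
Why: Brown asymmetric alkoxyallylboration: deprotonation turns the oxygen-bearing carbon of 5 into a 1-oxyallyl anion (an α-alkoxy carbanion of reversed polarity), which after lithium-to-boron exchange attacks the carbonyl carbon of 3 through a closed Zimmerman–Traxler chair, so two carbons that are both natural acceptors are joined; the Z geometry of 7 gives the syn C5/C6 pair and the isopinocampheyl groups from (+)-α-pinene direct attack to the Si face of 3, giving (5R,6R).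

Step 4
Reactants: 9 4-[(2R,3R)-2-hydroxy-3-(methoxymethoxy)pent-4-en-1-yl]-2-methoxyphenyl acetate
Product: 11 4-{[(2R,3R)-5-hydroxy-3-(methoxymethoxy)oxolan-2-yl]methyl}-2-methoxyphenyl acetate (both anomers), via hydroxy aldehyde 10 (not isolated)
Conditions: PdCl2(PhCN)2 (12 mol %), CuCl2·2H2O (12 mol %), AgNO2 (6 mol %), t-BuOH/MeNO2 15:1, O2 (1 atm), rt
Reagents that add atoms: dioxygen, O=O
Why: Aldehyde-selective (anti-Markovnikov) Wacker-type oxidation with nitrite co-catalysis: the allylic C–O bond reinforces delivery of oxygen to the terminal carbon, the acetate, MOM ether and C5/C6 centres are untouched under these near-neutral conditions, and 10 is trapped at once by the C6 hydroxyl as the five-membered lactol, whose anomeric centre is erased in step 6.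

Step 5
Reactants: 12 acetovanillone (1-(4-hydroxy-3-methoxyphenyl)ethanone)
Product: 13 [2-methoxy-4-(1-trimethylsilyloxyvinyl)phenoxy]trimethylsilane
Conditions: TMSOTf (2.3 equiv), Et3N (3 equiv), CH2Cl2, 0 °C to rt; pentane extraction, bulb-to-bulb distillation
Reagents that add atoms: trimethylsilyl triflate, C[Si](C)(C)OS(=O)(=O)C(F)(F)F
Why: Soft enolisation with silyl triflate and amine: the phenol and the methyl ketone are silylated in one operation, so one reagent gives both the carbon nucleophile and a traceless phenol mask.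

Step 6
Reactants: 11 4-{[(2R,3R)-5-hydroxy-3-(methoxymethoxy)oxolan-2-yl]methyl}-2-methoxyphenyl acetate; 13 [2-methoxy-4-(1-trimethylsilyloxyvinyl)phenoxy]trimethylsilane
Product: 16 4-{[(2R,3R,5R)-5-[2-(4-hydroxy-3-methoxyphenyl)-2-oxoethyl]-3-(methoxymethoxy)oxolan-2-yl]methyl}-2-methoxyphenyl acetate, via oxocarbenium ion 14 (not isolated), via aryl silyl ether 15 (not isolated)
Conditions: 13 (3 equiv), BF3·OEt2 (1.5 equiv, added last), CH2Cl2, −78 °C, 1 h; sat. aq NaHCO3, then dilute aq citric acid wash
Reagents that add atoms: none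
Why: Lewis-acid-promoted γ-lactol substitution (Mukaiyama-type C-glycosylation): BF3·OEt2 ionises 11 to 14, which reacts through the envelope with the C5 alkoxy group pseudoaxial and the C6 arylmethyl group pseudoequatorial, and inside attack of the enol silane (the stereoelectronic model for five-membered oxocarbenium ions) places the new C3 side chain cis to the C5 oxygen, that is (3R) and all-cis.

Step 7
Reactants: 16 4-{[(2R,3R,5R)-5-[2-(4-hydroxy-3-methoxyphenyl)-2-oxoethyl]-3-(methoxymethoxy)oxolan-2-yl]methyl}-2-methoxyphenyl acetate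
Product: 17 renealtin A
Conditions: methanolic HCl (about 1.25 mol per litre), 40 °C, 6 h
Reagents that add atoms: none
Why: Acid-catalysed acetal exchange and transesterification in methanol remove the MOM ether and the aryl acetate in one operation without breaking any bond to C3, C5 or C6, and acid avoids the base-induced retro-oxa-Michael epimerisation at C3.

## Compound list
1 | eugenyl acetate (4-allyl-2-methoxyphenyl acetate) | C=CCc1ccc(OC(C)=O)c(OC)c1 | starting material
2 | 2-methoxy-4-[(1,2,4-trioxolan-3-yl)methyl]phenyl acetate (ozonide) | COc1cc(CC2OCOO2)ccc1OC(C)=O | intermediate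
3 | 2-methoxy-4-(2-oxoethyl)phenyl acetate | COc1cc(CC=O)ccc1OC(C)=O | intermediate
4 | allyl alcohol | C=CCO | starting material
5 | allyl methoxymethyl ether | C=CCOCOC | intermediate
6 | (Z)-3-(methoxymethoxy)allyllithium | COCO/C=C\C[Li] | intermediate
7 | [(Z)-3-(methoxymethoxy)allyl]bis(isopinocampheyl)borane, Ipc groups from (+)-α-pinene | COCO/C=C\CB([C@@H]1C[C@@H]2C[C@H]([C@H]1C)C2(C)C)[C@@H]1C[C@@H]2C[C@H]([C@H]1C)C2(C)C | intermediate
8 | O-bis(isopinocampheyl)boryl derivative of 9 (borinate) | COc1cc(C[C@@H](OB([C@@H]2C[C@@H]3C[C@H]([C@H]2C)C3(C)C)[C@@H]2C[C@@H]3C[C@H]([C@H]2C)C3(C)C)[C@H](OCOC)C=C)ccc1OC(C)=O | intermediate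
9 | 4-[(2R,3R)-2-hydroxy-3-(methoxymethoxy)pent-4-en-1-yl]-2-methoxyphenyl acetate | COc1cc(C[C@@H](O)[C@H](OCOC)C=C)ccc1OC(C)=O | intermediate
10 | 4-[(2R,3R)-2-hydroxy-3-(methoxymethoxy)-5-oxopentyl]-2-methoxyphenyl acetate | COc1cc(C[C@@H](O)[C@H](OCOC)CC=O)ccc1OC(C)=O | intermediate
11 | 4-{[(2R,3R)-5-hydroxy-3-(methoxymethoxy)oxolan-2-yl]methyl}-2-methoxyphenyl acetate (anomers) | COc1cc(C[C@H]2OC(O)C[C@H]2OCOC)ccc1OC(C)=O | intermediate
12 | acetovanillone | CC(=O)c1ccc(O)c(OC)c1 | starting material
13 | [2-methoxy-4-(1-trimethylsilyloxyvinyl)phenoxy]trimethylsilane | C=C(O[Si](C)(C)C)c1ccc(O[Si](C)(C)C)c(OC)c1 | intermediate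
14 | (2R,3R)-2-(4-acetoxy-3-methoxybenzyl)-3-(methoxymethoxy)-3,4-dihydro-2H-furan-1-ium | COc1cc(C[C@H]2[O+]=CC[C@H]2OCOC)ccc1OC(C)=O | intermediate
15 | O-trimethylsilyl ether of 16 at the ketone-side phenol | COc1cc(C[C@H]2O[C@@H](CC(=O)c3ccc(O[Si](C)(C)C)c(OC)c3)C[C@H]2OCOC)ccc1OC(C)=O | intermediate
16 | 4-{[(2R,3R,5R)-5-[2-(4-hydroxy-3-methoxyphenyl)-2-oxoethyl]-3-(methoxymethoxy)oxolan-2-yl]methyl}-2-methoxyphenyl acetate | COc1cc(C[C@H]2O[C@@H](CC(=O)c3ccc(O)c(OC)c3)C[C@H]2OCOC)ccc1OC(C)=O | intermediate
17 | renealtin A | COc1cc(C[C@H]2O[C@@H](CC(=O)c3ccc(O)c(OC)c3)C[C@H]2O)ccc1O | target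

## Counts
Total step count: 7. Longest linear sequence: 5 (steps 1, 3, 4, 6, 7).

## Three steps most likely to fail

**Step 3.** Aldehyde 3 is enolisable and sensitive to Lewis acids. The aryl acetate must survive the peroxide work-up, and the ee depends on reagent quality.
- The fallback sets out from oxyallyllithium 6 and aldehyde 3 and comes back to the route at 9.
- Compound 6 is trapped with 2-isopropoxy-4,4,5,5-tetramethyl-1,3,2-dioxaborolane, then ethereal HCl. This gives the distillable, achiral (Z)-3-(methoxymethoxy)allyl pinacol boronate F1.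
- F1 adds to 3 in toluene at −30 °C under 5 mol % of the chiral phosphoric acid (S)-TRIP, chosen by analogy as the enantiomer expected to give Si-face addition. This gives the O-pinacolboryl adduct F2, which aqueous work-up hydrolyses to 9.
- The reversed-polarity carbon and the closed chair are kept. The absolute sense now comes from a Brønsted-acid catalyst acting on an isolable reagent, and neither BF3·OEt2 nor peroxide meets 3 or the acetate.

**Step 4.** The aldehyde/ketone ratio may fall with the free C6 hydroxyl nearby, and the lactol can be over-oxidised to the lactone.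
- The fallback sets out from 9 and comes back to the route at 10, hence 11.
- Cross metathesis of 9 with vinylboronic acid pinacol ester (second-generation Grubbs catalyst, CH2Cl2, 40 °C) gives the (E)-alkenyl pinacol boronate F3.
- Buffered H2O2 (pH 7, THF, 0 °C) turns the C–B bond into the enol, which tautomerises to 10 and closes to 11.
- The site of oxidation is then fixed by where boron sits, not by catalyst selectivity.

**Step 6.** Cation 14 can be captured by its own arene (para to the methoxy group) in a Friedel–Crafts closure. The MOM group may be lost or may participate, and a reactive enol silane may erode the diastereomer ratio.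

## Further compounds
F1 | step 3 | 2-[(Z)-3-(methoxymethoxy)allyl]-4,4,5,5-tetramethyl-1,3,2-dioxaborolane | COCO/C=C\CB1OC(C)(C)C(C)(C)O1
F2 | step 3 | O-pinacolboryl derivative of 9 | COc1cc(C[C@@H](OB2OC(C)(C)C(C)(C)O2)[C@H](OCOC)C=C)ccc1OC(C)=O
F3 | step 4 | 4-[(2R,3R,4E)-2-hydroxy-3-(methoxymethoxy)-5-(4,4,5,5-tetramethyl-1,3,2-dioxaborolan-2-yl)pent-4-en-1-yl]-2-methoxyphenyl acetate | COc1cc(C[C@@H](O)[C@H](OCOC)/C=C/B2OC(C)(C)C(C)(C)O2)ccc1OC(C)=O
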